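All runs stem from a simulated flask with constants of no real substance; scatter was added.

Each percent of substrate charged either still stands or has gone, so I booked this flask by where the lost substrate went.

the same everywhere: gas phase 130 mM (held)
- Tuesday's: substrate 1 M; the very flask that is asked about, followed so far
- flask: substrate 1.0 M; time 10 min

Tuesday's run (percent of the substrate charged)

| time / s | target / % | substrate / % |
|---|---|---|
| 10.0 | 0 | 90 |
| 20.0 | 8 | 86 |
| 30.0 | 9 | 83 |
| 40.0 | 11 | 72 |
| 50.0 | 14 | 65 |
| 60.0 | 17 | 60 |
| 80.0 | 20 | 50 |

(scatter of a reading: 2 percentage points)

- at the start none of the gas phase is in solution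

- the target standing at 10 min, as a percentage of the substrate charged
- the change that raises the amount of target at 10 min, in percent of the substrate charged most ("none" if none brings more than 2 percentage points) (alder / oak / none)
- amount of target at 10 min, in percent of the substrate charged, after alder

- alder: doubling the transfer coefficient of the gas phase, all else as stated
- oak: doubling the saturation concentration of gas phase, all else as stated

By 10.0 s Tuesday's flask had lost 10 percentage points of substrate with 0% of target read. Between then and 80.0 s it gained 20 points of target for 40 points of substrate, so its share, the target gained per substrate lost between two moments (a selectivity), read 50.0%. Tuesday's substrate read half at 80.0 s, and at that pace of halving I reckoned 0.552% for 10 min. So I took this flask's charge as used by then, and the 90% read at 10.0 s, at that share, gave my own estimate of 45.0%.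

The forecast, higher than mine, said 48%, 60% after alder, and oak as the best change, holding that “Doubling saturation helps in either regime”.

The flask gave 59.4%, and 66.9% after alder, and oak gained more, 13 points against 7.5 points.

    gas phase ⇌ dissolved gas, rate k1*(csat - [dissolved gas]) (kL = 0.0358 s⁻¹)
    substrate + dissolved gas → target (k = 0.104 M⁻¹ s⁻¹)
    substrate → side product (k = 0.00142 s⁻¹)
    2 substrate → homo dimer (k = 0.00216 M⁻¹ s⁻¹)

Between 1.00 min and 5.00 min this flask's share was 70.0%, above the 50.0% read on Tuesday up to 80.0 s, while its dissolved gas rose from 34.4% to 83.7% of saturation. With 0.40 M of substrate in place of 1.0 M, the neighbour flask's share from charge to 10.0 min was 75.5%, against 59.4% in this flask.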